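## Retrosynthetic overview

- The plan rests on ring A (O, C7', C8', C8, C9): its C7' aryl, the C9' carbon on C8' and the C8 hydroxyl lie on alternating faces, which is the pattern left by two successive anti additions across the C8=C8' bond of a γ-aryl butenolide (lignan numbering; ring B = O, C7, C8, C8', C9').
- Target 21 ⇒ bis-silyl ether 20 ⇒ lactone 18 (C9 as C=O) ⇒ ring B opened at O–C9' to triol 16 ⇒ silane 15 (C9'–Si as masked C9'–OH).
- Key disconnection: C8'–C9' and C8–OH of 15 are removed together, back to butenolide 11, the silylmethyl Grignard reagent 13 and an oxaziridine oxygen.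
- 11 ⇒ butenolide 7 + aldehyde 2 (C7–C8, selenolate-triggered Michael–aldol, then selenoxide elimination); 7 ⇒ 2 + methyl propiolate (C7'–C8', catalytic asymmetric alkynylation, then semi-hydrogenation and lactonisation).
- Ring order: ring A first (closed as the butenolide in step 3 and never opened), ring B second (step 10); C7' is the only centre set by a catalyst, and C7, C8' and C8 are relayed from it.

Key step: step 7

Remarks:
- Ar = 3-methoxy-4-(triisopropylsilyloxy)phenyl. The phenols are carried as TIPS rather than TBS ethers, because an aryl TBS ether is not expected to survive the bicarbonate/peroxide oxidation of step 8.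
- The descriptors at C7' and C7 change along the route only through changes in CIP priority; no step inverts either centre.
- Assumption: the ProPhenol antipode used in step 2 is the one that sends the alkynyl group to the Re face of 2; this is to be fixed on the first batch by Mosher ester analysis.

## Route

Step 1
Reactants: 1 vanillin
Product: 2 3-methoxy-4-(triisopropylsilyloxy)benzaldehyde
Conditions: i-Pr3SiCl (1.1 equiv), imidazole (2 equiv), DMF, rt
Reagents that add atoms: triisopropylsilyl chloride, CC(C)[Si](Cl)(C(C)C)C(C)C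
Why: Imidazole-promoted O-silylation of the phenol gives a hindered aryl silyl ether that should last through the organometallic, bicarbonate/peroxide, hydride and Lewis acid steps and still fall to fluoride at the end.

Step 2
Reactants: 2 3-methoxy-4-(triisopropylsilyloxy)benzaldehyde; 3 methyl propiolate
Product: 5 methyl (S)-4-hydroxy-4-Ar-but-2-ynoate, via methyl 3-(methylzincio)prop-2-ynoate 4 (not isolated)
Conditions: 3 (3 equiv), Me2Zn (3 equiv), ProPhenol ligand (10 mol %), Ph3P=O (20 mol %), toluene, 4 °C; aq. NH4Cl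
Reagents that add atoms: none
Why: Catalytic asymmetric alkynylation of an aldehyde by a dinuclear zinc–ProPhenol complex: Me2Zn metalates 3 and the alkynylzinc 4 is delivered to the Re face of 2 inside the chiral pocket, which sets C7' (S here because the alkynyl group outranks the aryl group).

Step 3
Reactants: 5 methyl (S)-4-hydroxy-4-Ar-but-2-ynoate
Product: 7 (R)-5-Ar-furan-2(5H)-one, via methyl (R,Z)-4-hydroxy-4-Ar-but-2-enoate 6 (not isolated)
Conditions: H2 (1 atm), Pd/CaCO3 poisoned with Pb(OAc)2, quinoline, EtOAc, rt; then PPTS (5 mol %), CH2Cl2, rt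
Reagents that add atoms: none
Why: Lindlar semi-hydrogenation gives the Z-enoate 6, whose hydroxyl lies next to the ester and lactonises by intramolecular transesterification under mild acid, and since no base is present the acidic C7' centre should be kept.

Step 4
Reactants: 7 (R)-5-Ar-furan-2(5H)-one; 2 3-methoxy-4-(triisopropylsilyloxy)benzaldehyde
Product: 9 (3S,4R,5S)-3-[(R)-hydroxy(Ar)methyl]-5-Ar-4-(phenylselanyl)dihydrofuran-2(3H)-one, via lithium enolate 8 (not isolated)
Conditions: PhSeH (1.1 equiv), n-BuLi (1.05 equiv), THF, –78 °C; add 7 + 2 (1.2 equiv), –78 °C; AcOH, –78 °C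
Reagents that add atoms: benzeneselenol (used as its lithium salt), [SeH]c1ccccc1
Why: Selenolate-triggered Michael–aldol sequence (a two-stage Morita–Baylis–Hillman surrogate): the weakly basic selenolate adds to C8' trans to the C7' aryl, the ring-locked E-enolate 8 meets 2 on the face away from selenium through a Zimmerman–Traxler chair that gives the anti aldol, and this relay fixes C7 relative to C7'.

Step 5
Reactants: 9 (3S,4R,5S)-3-[(R)-hydroxy(Ar)methyl]-5-Ar-4-(phenylselanyl)dihydrofuran-2(3H)-one
Product: 11 (R)-3-[(S)-hydroxy(Ar)methyl]-5-Ar-furan-2(5H)-one, via selenoxide 10 (not isolated)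
Conditions: 30% H2O2 (3 equiv), NaHCO3, CH2Cl2/H2O, 0 °C → rt
Reagents that add atoms: none
Why: Selenoxide syn-elimination: of the two hydrogens cis to selenium, the acidic H8 next to the carbonyl should be taken in preference to H7' on the oxygen-bearing carbon, which restores the conjugated C8=C8' bond and leaves C7 and C7' untouched.

Step 6
Reactants: 12 (chloromethyl)isopropoxydimethylsilane
Product: 13 [(isopropoxydimethylsilyl)methyl]magnesium chloride
Conditions: Mg turnings (1.3 equiv), BrCH2CH2Br (cat.), THF, rt → 45 °C; titrated and used at once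
Reagents that add atoms: magnesium, [Mg]
Why: Grignard formation by insertion of magnesium into the primary α-silyl C–Cl bond, the hindered Si–O-i-Pr group being slow to react with the reagent.

Step 7
Reactants: 11 (R)-3-[(S)-hydroxy(Ar)methyl]-5-Ar-furan-2(5H)-one; 13 [(isopropoxydimethylsilyl)methyl]magnesium chloride
Product: 15 (3S,4S,5R)-3-hydroxy-3-[(S)-hydroxy(Ar)methyl]-4-[(isopropoxydimethylsilyl)methyl]-5-Ar-dihydrofuran-2(3H)-one, via chloromagnesium enolate alkoxide 14 (not isolated)
Conditions: 13 (3.0 equiv, slow addition), CuBr·SMe2 (20 mol %), THF, –78 → –40 °C; then (±)-trans-2-(phenylsulfonyl)-3-phenyloxaziridine (2.5 equiv), –78 °C; aq. NH4Cl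
Reagents that add atoms: 2-(phenylsulfonyl)-3-phenyloxaziridine, O=S(=O)(N1OC1c1ccccc1)c1ccccc1
Why: The first equivalent of 13 deprotonates the C7 hydroxyl, and the chloromagnesium alkoxide, which is no leaving group, chelates the lactone carbonyl; the cuprate formed from 13 and monovalent copper then adds to C8' by π-complexation, oxidative addition to a σ-alkylcopper species of trivalent copper and reductive elimination, which makes C8'–C9' and leaves the magnesium enolate 14. The oxaziridine then gives up its oxygen to C8 of 14 by attack of the enolate carbon on the weak N–O bond, which makes C8–O. The closest known reaction type is the conjugate addition of an organocopper reagent to an enoate followed in the same flask by hydroxylation of the enolate with an N-sulfonyloxaziridine (Davis oxidation), combined with the copper-catalysed conjugate hydroxymethylation that this silylmethyl Grignard reagent is known for; no ring is closed. C8' is set by the C7' aryl, which blocks its own face of the planar butenolide so that the silylmethyl group enters trans to it; C8 is set by the new C9' arm, the oxidant coming from the opposite face, which places the hydroxyl trans to C9' and the C7 side chain cis to it as ring B will need. The step needs 1,4- over 1,2-addition and addition faster than removal of the acidic C7' proton, which the copper catalysis, the slow addition of 13 at –78 °C and the activating chelate should secure, and it needs the enolate not to expel the C7 oxygen, which the negative charge on that oxygen secures.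

Step 8
Reactants: 15 (3S,4S,5R)-3-hydroxy-3-[(S)-hydroxy(Ar)methyl]-4-[(isopropoxydimethylsilyl)methyl]-5-Ar-dihydrofuran-2(3H)-one
Product: 16 (3S,4S,5R)-3-hydroxy-4-(hydroxymethyl)-3-[(S)-hydroxy(Ar)methyl]-5-Ar-dihydrofuran-2(3H)-one
Conditions: 30% H2O2 (10 equiv), KHCO3 (2 equiv), THF/MeOH 1:1, rt → 40 °C, no fluoride; aq. Na2S2O3
Reagents that add atoms: hydrogen peroxide, OO
Why: Tamao oxidation: hydroperoxide adds to the alkoxysilane and C9' migrates from silicon to oxygen, which turns C9'–Si into C9'–OH without touching a stereocentre, and fluoride is left out so that the aryl O–Si bonds are kept.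

Step 9
Reactants: 16 (3S,4S,5R)-3-hydroxy-4-(hydroxymethyl)-3-[(S)-hydroxy(Ar)methyl]-5-Ar-dihydrofuran-2(3H)-one
Product: 17 (3S,4S,5R)-3-hydroxy-3-[(S)-hydroxy(Ar)methyl]-4-[(p-tolylsulfonyloxy)methyl]-5-Ar-dihydrofuran-2(3H)-one
Conditions: TsCl (1.15 equiv), Et3N (2 equiv), Me3N·HCl (10 mol %), CH2Cl2, 0 °C
Reagents that add atoms: p-toluenesulfonyl chloride, Cc1ccc(cc1)S(Cl)(=O)=O
Why: Amine-catalysed sulfonylation should pick the unhindered primary C9' hydroxyl over the secondary benzylic C7 hydroxyl and the tertiary C8 hydroxyl on steric grounds.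

Step 10
Reactants: 17 (3S,4S,5R)-3-hydroxy-3-[(S)-hydroxy(Ar)methyl]-4-[(p-tolylsulfonyloxy)methyl]-5-Ar-dihydrofuran-2(3H)-one
Product: 18 (3R,3aS,6S,6aS)-6a-hydroxy-3,6-bis(Ar)tetrahydro-1H,3H-furo[3,4-c]furan-1-one
Conditions: NaH (1.2 equiv), THF, 0 °C; aq. NH4Cl
Reagents that add atoms: none
Why: Intramolecular Williamson etherification (5-exo-tet): the C7 alkoxide, held cis to C9' on ring A, displaces the tosylate and closes ring B cis-fused with C7 unchanged because the new bond forms at C9', while the C8 oxygen is trans to C9' and cannot reach it.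

Step 11
Reactants: 18 (3R,3aS,6S,6aS)-6a-hydroxy-3,6-bis(Ar)tetrahydro-1H,3H-furo[3,4-c]furan-1-one
Product: 19 (3R,3aS,6S,6aS)-3,6-bis(Ar)tetrahydro-1H,3H-furo[3,4-c]furan-1,6a-diol (lactol, both anomers)
Conditions: i-Bu2AlH (2.5 equiv), CH2Cl2, –78 °C; aq. potassium sodium tartrate
Reagents that add atoms: none
Why: Partial reduction of a lactone: the tetrahedral aluminium lactolate is stable at –78 °C and gives the lactol on work-up, one equivalent of hydride being spent on the tertiary hydroxyl, and the new C9 centre is of no consequence.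

Step 12
Reactants: 19 (3R,3aS,6S,6aS)-3,6-bis(Ar)tetrahydro-1H,3H-furo[3,4-c]furan-1,6a-diol
Product: 20 (1R,3aR,4S,6aS)-1,4-bis(Ar)tetrahydro-1H,3H-furo[3,4-c]furan-3a-ol
Conditions: Et3SiH (5 equiv), BF3·OEt2 (2 equiv), CH2Cl2, –78 → –40 °C; Et3N, then aq. NaHCO3
Reagents that add atoms: none
Why: Ionic hydrogenation of a lactol: BF3 ionises the anomeric C9–OH to an oxocarbenium ion that takes hydride from Et3SiH, so C9 becomes CH2, and at low temperature this ionisation should be much faster than that of the benzylic C7–O and C7'–O bonds.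

Step 13
Reactants: 20 (1R,3aR,4S,6aS)-1,4-bis(Ar)tetrahydro-1H,3H-furo[3,4-c]furan-3a-ol
Product: 21 (1R,3aR,4S,6aS)-1,4-bis(4-hydroxy-3-methoxyphenyl)tetrahydro-1H,3H-furo[3,4-c]furan-3a-ol, the (7S,8R,7'R,8'S) enantiomer of 8-hydroxypinoresinol
Conditions: Bu4NF (2.4 equiv), AcOH (2.4 equiv), THF, 0 °C
Reagents that add atoms: none
Why: Fluoride cleavage of the two aryl silyl ethers, buffered with acetic acid so that no free phenoxide can open the para benzylic ether bonds through a quinone methide.

## Compound list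

1 | vanillin | COc1cc(C=O)ccc1O | starting material
2 | 3-methoxy-4-(triisopropylsilyloxy)benzaldehyde | COc1cc(C=O)ccc1O[Si](C(C)C)(C(C)C)C(C)C | intermediate
3 | methyl propiolate | C#CC(=O)OC | starting material
4 | methyl 3-(methylzincio)prop-2-ynoate | C[Zn]C#CC(=O)OC | intermediate
5 | methyl (S)-4-hydroxy-4-Ar-but-2-ynoate | COc1cc([C@H](O)C#CC(=O)OC)ccc1O[Si](C(C)C)(C(C)C)C(C)C | intermediate
6 | methyl (R,Z)-4-hydroxy-4-Ar-but-2-enoate | C(/C(=O)OC)=C/[C@@H](O)c1ccc(O[Si](C(C)C)(C(C)C)C(C)C)c(OC)c1 | intermediate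
7 | (R)-5-Ar-furan-2(5H)-one | COc1cc([C@@H]2OC(=O)C=C2)ccc1O[Si](C(C)C)(C(C)C)C(C)C | intermediate
8 | lithium enolate of (4R,5S)-5-Ar-4-(phenylselanyl)dihydrofuran-2(3H)-one | COc1cc([C@@H]2OC([O-])=C[C@H]2[Se]c3ccccc3)ccc1O[Si](C(C)C)(C(C)C)C(C)C.[Li+] | intermediate
9 | (3S,4R,5S)-3-[(R)-hydroxy(Ar)methyl]-5-Ar-4-(phenylselanyl)dihydrofuran-2(3H)-one | COc1cc([C@@H]2OC(=O)[C@H]([C@@H](O)c3ccc(O[Si](C(C)C)(C(C)C)C(C)C)c(OC)c3)[C@H]2[Se]c4ccccc4)ccc1O[Si](C(C)C)(C(C)C)C(C)C | intermediate
10 | selenoxide of 9 (configuration at Se not defined) | COc1cc([C@@H]2OC(=O)[C@H]([C@@H](O)c3ccc(O[Si](C(C)C)(C(C)C)C(C)C)c(OC)c3)[C@H]2[Se](=O)c4ccccc4)ccc1O[Si](C(C)C)(C(C)C)C(C)C | intermediate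
11 | (R)-3-[(S)-hydroxy(Ar)methyl]-5-Ar-furan-2(5H)-one | COc1cc([C@@H]2OC(=O)C([C@@H](O)c3ccc(O[Si](C(C)C)(C(C)C)C(C)C)c(OC)c3)=C2)ccc1O[Si](C(C)C)(C(C)C)C(C)C | intermediate
12 | (chloromethyl)isopropoxydimethylsilane | CC(C)O[Si](C)(C)CCl | starting material
13 | [(isopropoxydimethylsilyl)methyl]magnesium chloride | CC(C)O[Si](C)(C)C[Mg]Cl | intermediate
14 | chloromagnesium enolate and C7 chloromagnesium alkoxide formed by addition of 13 to 11 | COc1cc([C@@H]2OC(O[Mg]Cl)=C([C@@H](O[Mg]Cl)c3ccc(O[Si](C(C)C)(C(C)C)C(C)C)c(OC)c3)[C@H]2C[Si](C)(C)OC(C)C)ccc1O[Si](C(C)C)(C(C)C)C(C)C | intermediate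
15 | (3S,4S,5R)-3-hydroxy-3-[(S)-hydroxy(Ar)methyl]-4-[(isopropoxydimethylsilyl)methyl]-5-Ar-dihydrofuran-2(3H)-one | COc1cc([C@@H]2OC(=O)[C@@](O)([C@@H](O)c3ccc(O[Si](C(C)C)(C(C)C)C(C)C)c(OC)c3)[C@H]2C[Si](C)(C)OC(C)C)ccc1O[Si](C(C)C)(C(C)C)C(C)C | intermediate
16 | (3S,4S,5R)-3-hydroxy-4-(hydroxymethyl)-3-[(S)-hydroxy(Ar)methyl]-5-Ar-dihydrofuran-2(3H)-one | COc1cc([C@@H]2OC(=O)[C@@](O)([C@@H](O)c3ccc(O[Si](C(C)C)(C(C)C)C(C)C)c(OC)c3)[C@H]2CO)ccc1O[Si](C(C)C)(C(C)C)C(C)C | intermediate
17 | primary p-toluenesulfonate of 16 | COc1cc([C@@H]2OC(=O)[C@@](O)([C@@H](O)c3ccc(O[Si](C(C)C)(C(C)C)C(C)C)c(OC)c3)[C@H]2COS(=O)(=O)c4ccc(C)cc4)ccc1O[Si](C(C)C)(C(C)C)C(C)C | intermediate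
18 | (3R,3aS,6S,6aS)-6a-hydroxy-3,6-bis(Ar)tetrahydro-1H,3H-furo[3,4-c]furan-1-one | COc1cc([C@@H]2OC(=O)[C@@]3(O)[C@H](c4ccc(O[Si](C(C)C)(C(C)C)C(C)C)c(OC)c4)OC[C@@H]23)ccc1O[Si](C(C)C)(C(C)C)C(C)C | intermediate
19 | (3R,3aS,6S,6aS)-3,6-bis(Ar)tetrahydro-1H,3H-furo[3,4-c]furan-1,6a-diol (both anomers) | COc1cc([C@@H]2OC(O)[C@@]3(O)[C@H](c4ccc(O[Si](C(C)C)(C(C)C)C(C)C)c(OC)c4)OC[C@@H]23)ccc1O[Si](C(C)C)(C(C)C)C(C)C | intermediate
20 | (1R,3aR,4S,6aS)-1,4-bis(Ar)tetrahydro-1H,3H-furo[3,4-c]furan-3a-ol | COc1cc([C@@H]2OC[C@@]3(O)[C@H](c4ccc(O[Si](C(C)C)(C(C)C)C(C)C)c(OC)c4)OC[C@@H]23)ccc1O[Si](C(C)C)(C(C)C)C(C)C | intermediate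
21 | (1R,3aR,4S,6aS)-1,4-bis(4-hydroxy-3-methoxyphenyl)tetrahydro-1H,3H-furo[3,4-c]furan-3a-ol | COc1cc([C@@H]2OC[C@@]3(O)[C@H](c4ccc(O)c(OC)c4)OC[C@@H]23)ccc1O | target

## Step count and risks

Total step count: 13. Longest linear sequence: 12 (steps 1–5 and 7–13, from vanillin); step 6 is a one-step side branch.

Steps most likely to fail:

Step 7. The Grignard reagent may remove the acidic C7' proton and so erode that centre. The conjugate addition to the alkoxide-bearing, α-branched acceptor may be slow. Oxygen transfer to the crowded enolate may show poor facial selectivity or lose out to capture of the sulfonimine. The fallback sets out from 11 and comes back at 16. The copper-catalysed addition of 13 is run with Me3SiCl and DMPU present, a silyl-accelerated conjugate addition that caps the C7 oxygen and traps the enolate as the bis(trimethylsilyl) ketene acetal F1. F1 is then epoxidised with m-CPBA/NaHCO3 at low temperature (Rubottom oxidation), the oxygen again entering trans to the C9' arm, to give the α-silyloxy lactone F2. F2 is submitted to the bicarbonate/peroxide conditions of step 8, which strip both Me3Si groups and oxidise the C–Si bond, and the route continues from 16.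

Step 4. The simple diastereoselection of the lithium aldol may be weak, giving a mixture at C7, or the selenolate addition may reverse before the aldol takes place. The fallback sets out from 7 and comes back at 11. α-Iodination (I2, pyridine, CH2Cl2) gives the 3-iodobutenolide F3. Nozaki–Hiyama–Kishi coupling of F3 with 2 (CrCl2, NiCl2 cat., a chiral oxazoline–sulfonamide ligand on chromium, MeCN/THF) then gives 11 directly, with C7 set by the ligand instead of by relay.

Step 12. The Lewis acid may ionise the benzylic C7–O or C7'–O bonds in competition with the lactol, leading to epimerisation or reductive ring opening. The fallback sets out from 18 and comes back at 21. The tertiary hydroxyl is silylated (Et3SiOTf, 2,6-lutidine) to give the triethylsilyl ether F4, and LiBH4 reduces the lactone to the 1,4-diol F5. MsCl/Et3N then closes ring A: either the C7' hydroxyl displaces the primary mesylate or the C9 hydroxyl captures the ionised benzylic mesylate, and both paths should place the aryl on the convex face. This gives the tris-silyl furofuran F6, from which Bu4NF/AcOH removes all three silyl groups to give 21.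

Further compounds
F1 | step 7 | bis(trimethylsilyl) ketene acetal from 11, 13 and Me3SiCl | COc1cc([C@@H]2OC(O[Si](C)(C)C)=C([C@@H](O[Si](C)(C)C)c3ccc(O[Si](C(C)C)(C(C)C)C(C)C)c(OC)c3)[C@H]2C[Si](C)(C)OC(C)C)ccc1O[Si](C(C)C)(C(C)C)C(C)C
F2 | step 7 | bis(trimethylsilyl) ether of 15 (C8–O and C7–O) | COc1cc([C@@H]2OC(=O)[C@@](O[Si](C)(C)C)([C@@H](O[Si](C)(C)C)c3ccc(O[Si](C(C)C)(C(C)C)C(C)C)c(OC)c3)[C@H]2C[Si](C)(C)OC(C)C)ccc1O[Si](C(C)C)(C(C)C)C(C)C
F3 | step 4 | (R)-3-iodo-5-Ar-furan-2(5H)-one | COc1cc([C@@H]2OC(=O)C(I)=C2)ccc1O[Si](C(C)C)(C(C)C)C(C)C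
F4 | step 12 | 6a-O-triethylsilyl ether of 18 | COc1cc([C@@H]2OC(=O)[C@@]3(O[Si](CC)(CC)CC)[C@H](c4ccc(O[Si](C(C)C)(C(C)C)C(C)C)c(OC)c4)OC[C@@H]23)ccc1O[Si](C(C)C)(C(C)C)C(C)C
F5 | step 12 | 1,4-diol from reduction of F4 (ring B tetrahydrofuran bearing C9 hydroxymethyl and C7' carbinol) | COc1cc([C@H](O)[C@@H]2CO[C@@H](c3ccc(O[Si](C(C)C)(C(C)C)C(C)C)c(OC)c3)[C@@]2(CO)O[Si](CC)(CC)CC)ccc1O[Si](C(C)C)(C(C)C)C(C)C
F6 | step 12 | 3a-O-triethylsilyl ether of 20 | COc1cc([C@@H]2OC[C@@]3(O[Si](CC)(CC)CC)[C@H](c4ccc(O[Si](C(C)C)(C(C)C)C(C)C)c(OC)c4)OC[C@@H]23)ccc1O[Si](C(C)C)(C(C)C)C(C)C
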